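**Retrosynthetic overview** (locants follow the benzofuranone core of the target: O1, C2=O, C3=CH2, C3a, C4–O-angelate, C5–side chain, C6–CH2OH, C7, C7a; side-chain stereocentre C2')
- Last events: desilylation, preceded by one palladium cascade on a cyclohexadienyl 2-bromoacrylate that closes the lactone (C3–C3a bond) and attaches the angelate at C4.
- The cyclohexadienol arises by E1cB opening and hydride reduction of a 7-oxanorbornene; the bridging oxygen stays on C7a and becomes the lactone ring oxygen.
- Key step: a catalytic enantioselective, dearomatising Diels–Alder reaction of a 2-alkylfuran with an acrylimide builds the carbocycle (C5–C6 and C7–C7a bonds) and sets C7a; C3a and C4 are later relayed from C7a.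
- The furan carries the C2' stereocentre, made from 2-acetylfuran by Wittig olefination and asymmetric hydrogenation.
- Ring order: six-membered carbocycle first (cycloaddition), γ-lactone second (palladium cascade).

Assumption: the target is the stereoisomer written in the SMILES, i.e. (3aR,4S,7aR) with a (2R)-5-hydroxypentan-2-yl group and a Z (angelate) ester; the stated senses of induction of the two chiral catalysts are assigned by analogy, and the antipodal ligand is used if either proves opposite.

**Step 1**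
Reactants: 1 2-acetylfuran; 2 (2-carboxyethyl)triphenylphosphonium bromide
Product: 4 (3E)-4-(furan-2-yl)pent-3-enoic acid, via ylide carboxylate 3 (not isolated)
Conditions: KOtBu (2.2 equiv), THF, 0 → 50 °C; aq. HCl; recrystallisation to pure E
Reagents that add atoms: (2-carboxyethyl)triphenylphosphonium bromide (2), OC(=O)CC[P+](c1ccccc1)(c1ccccc1)c1ccccc1.[Br-]
Why: Wittig olefination of the ketone by ylide 3; ylides carrying an anionic carboxylate give mainly the E trisubstituted alkene with aryl methyl ketones, the minor Z acid is removed by crystallisation, and no stereocentre is formed.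

**Step 2**
Reactants: 4 (3E)-4-(furan-2-yl)pent-3-enoic acid
Product: 6 methyl (4R)-4-(furan-2-yl)pentanoate, via (4R)-4-(furan-2-yl)pentanoic acid 5 (not isolated)
Conditions: H2 (6 atm), [Ir(cod)(L)][B(3,5-(CF3)2C6H3)4] (0.5 mol %; L = 7-[bis(3,5-di-tert-butylphenyl)phosphanyl]-7'-(4-benzyl-4,5-dihydro-1,3-oxazol-2-yl)-1,1'-spirobiindane, antipode that gives 4R), Et3N (0.5 equiv), MeOH, rt; then TMSCHN2, PhMe–MeOH, 0 °C
Reagents that add atoms: (trimethylsilyl)diazomethane, C[Si](C)(C)C=[N+]=[N-]
Why: Carboxylate-directed asymmetric hydrogenation of the E β,γ-unsaturated acid by the cationic iridium spiro phosphine–oxazoline catalyst sets the side-chain stereocentre (future C2') as R through ligand-controlled facial hydride delivery, the furan ring is inert under these mild conditions, and diazo-methylation in the same flask masks the acid for the Lewis-acid step.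

**Step 3** (key step)
Reactants: 6 methyl (4R)-4-(furan-2-yl)pentanoate; 7 3-(prop-2-enoyl)-1,3-oxazolidin-2-one
Product: 8 methyl (4R)-4-[(1R,2R,4R)-2-(2-oxo-1,3-oxazolidine-3-carbonyl)-7-oxabicyclo[2.2.1]hept-5-en-1-yl]pentanoate
Conditions: 6 (1.0 equiv), 7 (1.5 equiv), [Cu(L)](SbF6)2 (10 mol %; L = 2,2'-(propane-2,2-diyl)bis[(4R)-4-tert-butyl-4,5-dihydro-1,3-oxazole]), CH2Cl2, −78 °C, 48 h; cold quench; chromatography (endo isomer)
Reagents that add atoms: 3-(prop-2-enoyl)-1,3-oxazolidin-2-one (7), C=CC(=O)N1CCOC1=O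
Why: Catalytic enantioselective Diels–Alder reaction that dearomatises the furan: the imide chelates the square-planar divalent copper bis(oxazoline) cation, which leaves only the Cα-Si face open, and the 2-alkylfuran adds endo with its free α-carbon bonding to the acrylimide β-carbon ("ortho" orientation), fixing the oxygen-bearing bridgehead C4 (future C7a) as R; −78 °C preserves the kinetic adduct, the remote side-chain centre is unaffected, and the exo isomer (which would give the C7a epimer after ring opening) is removed by chromatography.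

**Step 4**
Reactants: 8 methyl (4R)-4-[(1R,2R,4R)-2-(2-oxo-1,3-oxazolidine-3-carbonyl)-7-oxabicyclo[2.2.1]hept-5-en-1-yl]pentanoate
Product: 10 (4R)-4-[(4R)-4-hydroxy-2-(hydroxymethyl)cyclohexa-1,5-dien-1-yl]pentan-1-ol, via dienol imide 9 (not isolated)
Conditions: LiN(SiMe3)2 (1.3 equiv), THF, −78 → −20 °C; then LiBH4 (4 equiv), MeOH (4 equiv), 0 °C → rt; aq. NaHCO3 work-up, Et3N-buffered silica, used at once
Reagents that add atoms: none
Why: E1cB ring opening, in which the imide enolate at C2 expels the strained bridging oxygen from C1 to give the conjugated dienyl imide 9 with the alkoxide left on the stereocentre (its C–O bond is untouched, so R is retained), followed by borohydride 1,2-reduction of imide and methyl ester to the two primary alcohols; the basic medium protects the acid-labile dienol from dehydration to the arene.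

**Step 5**
Reactants: 10 (4R)-4-[(4R)-4-hydroxy-2-(hydroxymethyl)cyclohexa-1,5-dien-1-yl]pentan-1-ol
Product: 11 (1R)-4-[(2R)-5-{[tert-butyl(dimethyl)silyl]oxy}pentan-2-yl]-5-({[tert-butyl(dimethyl)silyl]oxy}methyl)cyclohexa-2,4-dien-1-ol
Conditions: TBSCl (2.1 equiv), imidazole (3 equiv), CH2Cl2, −20 → 0 °C
Reagents that add atoms: tert-butyldimethylsilyl chloride, CC(C)(C)[Si](C)(C)Cl
Why: Sterically controlled silylation: the two primary hydroxyls react far faster than the secondary allylic one at low temperature, the basic medium avoids aromatisation, and no stereocentre is touched.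

**Step 6**
Reactants: 11 (1R)-4-[(2R)-5-{[tert-butyl(dimethyl)silyl]oxy}pentan-2-yl]-5-({[tert-butyl(dimethyl)silyl]oxy}methyl)cyclohexa-2,4-dien-1-ol; 12 2-bromoprop-2-enoic acid
Product: 13 (1R)-4-[(2R)-5-{[tert-butyl(dimethyl)silyl]oxy}pentan-2-yl]-5-({[tert-butyl(dimethyl)silyl]oxy}methyl)cyclohexa-2,4-dien-1-yl 2-bromoprop-2-enoate
Conditions: 12 (1.5 equiv), DIC (1.5 equiv), DMAP (0.1 equiv), CH2Cl2, −20 → 0 °C; used without delay
Reagents that add atoms: 2-bromoprop-2-enoic acid (12), C=C(Br)C(=O)O
Why: Steglich esterification acylates the oxygen without breaking the carbinol C–O bond, so the configuration is retained, and the cold non-acidic medium prevents ionisation of the dienyl ester.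

**Step 7**
Reactants: 13 (1R)-4-[(2R)-5-{[tert-butyl(dimethyl)silyl]oxy}pentan-2-yl]-5-({[tert-butyl(dimethyl)silyl]oxy}methyl)cyclohexa-2,4-dien-1-yl 2-bromoprop-2-enoate; 14 (2Z)-2-methylbut-2-enoic acid (angelic acid)
Product: 18 [(3aR,4S,7aR)-6-({[tert-butyl(dimethyl)silyl]oxy}methyl)-5-[(2R)-5-{[tert-butyl(dimethyl)silyl]oxy}pentan-2-yl]-3-methylidene-2-oxo-2,3,3a,4,7,7a-hexahydro-1-benzofuran-4-yl] (2Z)-2-methylbut-2-enoate, via cesium (2Z)-2-methylbut-2-enoate 15 (not isolated), via σ-vinyl complex [PdBr(PPh3)2(vinyl)] 16 (not isolated), via η3-allyl complex [PdBr(PPh3)(allyl)] 17 (not isolated)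
Conditions: Pd(PPh3)4 (5 mol %), 14 (3 equiv), Cs2CO3 (1.5 equiv), DMF, 35 °C, slow addition of 13
Reagents that add atoms: (2Z)-2-methylbut-2-enoic acid (14), C/C=C(/C)C(=O)O
Why: Proposed new method: zerovalent palladium inserts into the C–Br bond faster than it ionises the allylic ester; the σ-vinyl complex 16 of divalent palladium adds 5-exo and syn across the proximal diene double bond from the face of the tethering oxygen (cis ring fusion, C3a set as R) to give the η3-allyl complex 17 with palladium on the lactone face; angelate 15 then attacks from outside, anti to palladium, at the less substituted allyl terminus C4 (S, trans to the C3a–C3 bond), which keeps the tetrasubstituted 5,6-alkene; the closest known reactions are Heck–Tsuji–Trost cascades of 1,3-dienes with vinyl halides and nucleophiles (Larock-type heteroannulation) and palladium-catalysed cyclisations of dienyl alkynoates to α-alkylidene-γ-butyrolactones.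

**Step 8**
Reactants: 18 [(3aR,4S,7aR)-6-({[tert-butyl(dimethyl)silyl]oxy}methyl)-5-[(2R)-5-{[tert-butyl(dimethyl)silyl]oxy}pentan-2-yl]-3-methylidene-2-oxo-2,3,3a,4,7,7a-hexahydro-1-benzofuran-4-yl] (2Z)-2-methylbut-2-enoate
Product: 19 [(3aR,4S,7aR)-6-(hydroxymethyl)-5-[(2R)-5-hydroxypentan-2-yl]-3-methylidene-2-oxo-2,3,3a,4,7,7a-hexahydro-1-benzofuran-4-yl] (2Z)-2-methylbut-2-enoate
Conditions: HF·pyridine, pyridine, THF, 0 °C → rt
Reagents that add atoms: none
Why: Fluoride-driven desilylation (strong Si–F bond) with buffered HF·pyridine removes both primary silyl ethers, while the angelate, the allylic C4–O bond and the Michael-acceptor lactone survive the non-basic medium and no stereocentre is affected.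

**Compound list**
1 | 1-(furan-2-yl)ethan-1-one (2-acetylfuran) | CC(=O)c1ccco1 | starting material
2 | (2-carboxyethyl)triphenylphosphonium bromide | OC(=O)CC[P+](c1ccccc1)(c1ccccc1)c1ccccc1.[Br-] | starting material
3 | potassium 3-(triphenyl-λ5-phosphanylidene)propanoate (ylide carboxylate) | [K+].[O-]C(=O)CC=P(c1ccccc1)(c1ccccc1)c1ccccc1 | intermediate (not isolated)
4 | (3E)-4-(furan-2-yl)pent-3-enoic acid | C/C(=C\CC(=O)O)c1ccco1 | intermediate
5 | (4R)-4-(furan-2-yl)pentanoic acid | C[C@H](CCC(=O)O)c1ccco1 | intermediate (not isolated)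
6 | methyl (4R)-4-(furan-2-yl)pentanoate | C[C@H](CCC(=O)OC)c1ccco1 | intermediate
7 | 3-(prop-2-enoyl)-1,3-oxazolidin-2-one | C=CC(=O)N1CCOC1=O | starting material
8 | methyl (4R)-4-[(1R,2R,4R)-2-(2-oxo-1,3-oxazolidine-3-carbonyl)-7-oxabicyclo[2.2.1]hept-5-en-1-yl]pentanoate (endo) | COC(=O)CC[C@@H](C)[C@@]12O[C@@H](C=C1)C[C@H]2C(=O)N1CCOC1=O | intermediate
9 | methyl (4R)-4-[(4R)-4-hydroxy-2-(2-oxo-1,3-oxazolidine-3-carbonyl)cyclohexa-1,5-dien-1-yl]pentanoate (lithium alkoxide in the flask) | COC(=O)CC[C@@H](C)C1=C(C(=O)N2CCOC2=O)C[C@@H](O)C=C1 | intermediate (not isolated)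
10 | (4R)-4-[(4R)-4-hydroxy-2-(hydroxymethyl)cyclohexa-1,5-dien-1-yl]pentan-1-ol | OCCC[C@@H](C)C1=C(CO)C[C@@H](O)C=C1 | intermediate
11 | (1R)-4-[(2R)-5-{[tert-butyl(dimethyl)silyl]oxy}pentan-2-yl]-5-({[tert-butyl(dimethyl)silyl]oxy}methyl)cyclohexa-2,4-dien-1-ol | CC(C)(C)[Si](C)(C)OCCC[C@@H](C)C1=C(CO[Si](C)(C)C(C)(C)C)C[C@@H](O)C=C1 | intermediate
12 | 2-bromoprop-2-enoic acid | C=C(Br)C(=O)O | starting material
13 | (1R)-4-[(2R)-5-{[tert-butyl(dimethyl)silyl]oxy}pentan-2-yl]-5-({[tert-butyl(dimethyl)silyl]oxy}methyl)cyclohexa-2,4-dien-1-yl 2-bromoprop-2-enoate | CC(C)(C)[Si](C)(C)OCCC[C@@H](C)C1=C(CO[Si](C)(C)C(C)(C)C)C[C@@H](OC(=O)C(Br)=C)C=C1 | intermediate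
14 | (2Z)-2-methylbut-2-enoic acid (angelic acid) | C/C=C(/C)C(=O)O | starting material
15 | cesium (2Z)-2-methylbut-2-enoate | C/C=C(/C)C(=O)[O-].[Cs+] | intermediate (not isolated)
16 | σ-vinyl complex of divalent palladium, trans-[PdBr(PPh3)2(C(=CH2)CO2R)], R = dienyl residue of 13 (PPh3 omitted in SMILES) | CC(C)(C)[Si](C)(C)OCCC[C@@H](C)C1=C(CO[Si](C)(C)C(C)(C)C)C[C@@H](OC(=O)C(=C)[Pd]Br)C=C1 | intermediate (not isolated)
17 | η3-allyl complex of divalent palladium, [PdBr(PPh3)(η3-C4–C5–C6 allyl)], drawn as its C4 σ-form with Pd cis to the C3a–C3 bond (PPh3 omitted in SMILES) | C=C1C(=O)O[C@@H]2CC(CO[Si](C)(C)C(C)(C)C)=C([C@H](C)CCCO[Si](C)(C)C(C)(C)C)[C@H]([Pd]Br)[C@H]12 | intermediate (not isolated)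
18 | [(3aR,4S,7aR)-6-({[tert-butyl(dimethyl)silyl]oxy}methyl)-5-[(2R)-5-{[tert-butyl(dimethyl)silyl]oxy}pentan-2-yl]-3-methylidene-2-oxo-2,3,3a,4,7,7a-hexahydro-1-benzofuran-4-yl] (2Z)-2-methylbut-2-enoate | C=C1C(=O)O[C@@H]2CC(CO[Si](C)(C)C(C)(C)C)=C([C@H](C)CCCO[Si](C)(C)C(C)(C)C)[C@@H](OC(=O)/C(C)=C\C)[C@H]12 | intermediate
19 | [(3aR,4S,7aR)-6-(hydroxymethyl)-5-[(2R)-5-hydroxypentan-2-yl]-3-methylidene-2-oxo-2,3,3a,4,7,7a-hexahydro-1-benzofuran-4-yl] (2Z)-2-methylbut-2-enoate (CNP0106570.2) | C=C1C(=O)O[C@@H]2CC(CO)=C([C@H](C)CCCO)[C@@H](OC(=O)/C(C)=C\C)[C@H]12 | target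

**Step count**
Total: 8 steps. Longest linear sequence: 8 steps (1 → 19; the route is fully linear, with 2, 7, 12 and 14 entering as purchased building blocks).

**Steps most likely to fail, with fallbacks**

Step 7 is the least certain. Zerovalent palladium may ionise the dienyl ester and aromatise it, the allyl complex may undergo β-hydride elimination, or the carboxylate may be delivered from the metal to the wrong face. The fallback replaces the organopalladium cascade by a radical cyclisation–oxygenation and esterifies afterwards. It sets out from 13: Bu3SnH in toluene under a stream of dry air (0 °C → rt, then PPh3) generates the α-acrylyl σ-radical, which closes 5-exo onto the diene to give the cis-fused lactone. The resulting allyl radical is trapped by O2 at the less hindered terminus, anti to the new ring, and reduction of the hydroperoxide gives (3aS,4S,7aR)-6-({[tert-butyl(dimethyl)silyl]oxy}methyl)-5-[(2R)-5-{[tert-butyl(dimethyl)silyl]oxy}pentan-2-yl]-4-hydroxy-3-methylidene-3a,4,7,7a-tetrahydro-1-benzofuran-2(3H)-one F6. Angelic acid 14 is then attached through its mixed anhydride with 2,4,6-trichlorobenzoyl chloride (Et3N, toluene, 80 °C, conditions that keep the Z geometry), and the route is rejoined at 18.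

Step 3 may give Friedel–Crafts alkylation at the free furan α-position under Lewis acid, the wrong regio- or exo isomer, or cycloreversion. The fallback gives up catalyst control of the ring configuration and obtains it by separation after ring opening. It sets out from 6: an uncatalysed cycloaddition with ethyl acrylate at 12 kbar (CH2Cl2, rt, no Lewis acid and hence no Friedel–Crafts pathway) gives ethyl 1-[(2R)-5-methoxy-5-oxopentan-2-yl]-7-oxabicyclo[2.2.1]hept-5-ene-2-carboxylate F1 as a mixture of ring stereoisomers. LiN(SiMe3)2 (THF, −78 → 0 °C) opens every isomer to ethyl 5-hydroxy-2-[(2R)-5-methoxy-5-oxopentan-2-yl]cyclohexa-1,3-diene-1-carboxylate F2, in which the endo/exo information is erased and only the two carbinol epimers remain. These are separated by lipase-mediated acetylation with vinyl acetate or by preparative HPLC on a chiral phase to give ethyl (5R)-5-hydroxy-2-[(2R)-5-methoxy-5-oxopentan-2-yl]cyclohexa-1,3-diene-1-carboxylate F3. Reduction of both esters with i-Bu2AlH (CH2Cl2, −78 °C) rejoins the route at 10.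

Step 4 may fail because the imide enolate fragments, because borohydride opens the oxazolidinone ring, or because the electron-rich triol dehydrates to the arene. The fallback separates acyl exchange, ring opening and reduction, and keeps the dienol ester-stabilised until the last operation. It sets out from 8: MeOMgBr (MeOH–CH2Cl2, 0 °C) exchanges the imide for an ester to give methyl (1R,2R,4R)-1-[(2R)-5-methoxy-5-oxopentan-2-yl]-7-oxabicyclo[2.2.1]hept-5-ene-2-carboxylate F4. Its ester enolate (LiN(SiMe3)2, THF, −78 → 0 °C) undergoes the E1cB opening to methyl (5R)-5-hydroxy-2-[(2R)-5-methoxy-5-oxopentan-2-yl]cyclohexa-1,3-diene-1-carboxylate F5, which can be purified and stored. Reduction with i-Bu2AlH (CH2Cl2, −78 °C) then rejoins the route at 10 immediately before silylation.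

**Further compounds**
F1 | step 3 | ethyl 1-[(2R)-5-methoxy-5-oxopentan-2-yl]-7-oxabicyclo[2.2.1]hept-5-ene-2-carboxylate (mixture of ring stereoisomers) | COC(=O)CC[C@@H](C)C12OC(C=C1)CC2C(=O)OCC
F2 | step 3 | ethyl 5-hydroxy-2-[(2R)-5-methoxy-5-oxopentan-2-yl]cyclohexa-1,3-diene-1-carboxylate (both C5 epimers) | COC(=O)CC[C@@H](C)C1=C(C(=O)OCC)CC(O)C=C1
F3 | step 3 | ethyl (5R)-5-hydroxy-2-[(2R)-5-methoxy-5-oxopentan-2-yl]cyclohexa-1,3-diene-1-carboxylate | COC(=O)CC[C@@H](C)C1=C(C(=O)OCC)C[C@@H](O)C=C1
F4 | step 4 | methyl (1R,2R,4R)-1-[(2R)-5-methoxy-5-oxopentan-2-yl]-7-oxabicyclo[2.2.1]hept-5-ene-2-carboxylate | COC(=O)CC[C@@H](C)[C@@]12O[C@@H](C=C1)C[C@H]2C(=O)OC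
F5 | step 4 | methyl (5R)-5-hydroxy-2-[(2R)-5-methoxy-5-oxopentan-2-yl]cyclohexa-1,3-diene-1-carboxylate | COC(=O)CC[C@@H](C)C1=C(C(=O)OC)C[C@@H](O)C=C1
F6 | step 7 | (3aS,4S,7aR)-6-({[tert-butyl(dimethyl)silyl]oxy}methyl)-5-[(2R)-5-{[tert-butyl(dimethyl)silyl]oxy}pentan-2-yl]-4-hydroxy-3-methylidene-3a,4,7,7a-tetrahydro-1-benzofuran-2(3H)-one | C=C1C(=O)O[C@@H]2CC(CO[Si](C)(C)C(C)(C)C)=C([C@H](C)CCCO[Si](C)(C)C(C)(C)C)[C@@H](O)[C@H]12
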